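The quinone ring is traced back to a resorcinol-type acetophenone, and that arene to a [4+2] union of an open-chain tetraoxygenated diene with but-3-yn-2-one. In quinone numbering (C1=O, C2–OH, C3–henicosyl, C4=O, C5–OMe, C6–H) the contiguous C2–C5 array is exactly the backbone of a 2-alkylated 4-methoxyacetoacetate. Its bis(trimethylsilyl) dienol ether therefore already holds the chain, three oxygens and the one methyl ether in the right order. One operation forms C1–C2 and C5–C6, closes the only ring, aromatises it by loss of the ester methoxy group and leaves an acetyl group at C1 as a masked hydroxyl. Dakin oxidation and oxidation to the quinone finish the route.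

Key step: step 5

Remark on the chemistry: the target has no stereocentre, so the racemic centre of the alkylated keto ester, the enol ether and ketene acetal geometries and the two sp3 ring carbons of the cycloadduct are left uncontrolled, since all are erased later; ring atoms are numbered as in the quinone throughout.

Step 1
Reactants: 1 henicosan-1-ol
Product: 2 1-iodohenicosane
Conditions: I2, PPh3, imidazole, CH2Cl2, 0 → 20 °C
Reagents that add atoms: iodine, [I][I]
Why: Appel-type iodination, in which the alcohol oxygen is activated as an alkoxyphosphonium ion and displaced by iodide in an SN2 reaction at an unhindered primary carbon, is routine for long-chain fatty alcohols.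

Step 2
Reactants: 2 1-iodohenicosane; 3 methyl 4-methoxy-3-oxobutanoate (methyl 4-methoxyacetoacetate)
Product: 4 methyl 2-henicosyl-4-methoxy-3-oxobutanoate (racemic)
Conditions: NaH, THF/DMF (4:1), 0 °C; then 2, 60 °C (3 in 1.5-fold excess)
Reagents that add atoms: none
Why: Acetoacetic ester C-alkylation, in which the stabilised sodium enolate of the carbon between the two carbonyl groups displaces iodide from the unbranched primary iodide by SN2; the excess of the inexpensive keto ester limits double alkylation, and the stereocentre created is racemic and disappears in step 3.

Step 3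
Reactants: 4 methyl 2-henicosyl-4-methoxy-3-oxobutanoate
Product: 5 methyl 2-henicosyl-4-methoxy-3-(trimethylsilyloxy)but-2-enoate (E/Z mixture)
Conditions: Me3SiCl, Et3N, toluene, 20 °C, 72 h; filtration under argon, crude used
Reagents that add atoms: chlorotrimethylsilane, C[Si](C)(C)Cl
Why: Enol silylation of a β-keto ester with a chlorosilane and a tertiary amine, the standard first stage in the preparation of 1-alkoxy-1,3-bis(silyloxy)dienes, should give the conjugated silyl enol ether, whose double-bond geometry is irrelevant because this bond becomes the central single bond of the diene.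

Step 4
Reactants: 5 methyl 2-henicosyl-4-methoxy-3-(trimethylsilyloxy)but-2-enoate
Product: 6 (3Z)-2-henicosyl-1,4-dimethoxy-1,3-bis(trimethylsilyloxy)buta-1,3-diene
Conditions: LiN(iPr)2, THF, −78 °C; Me3SiCl, −78 → 20 °C; hexane, filtration under argon, crude used
Reagents that add atoms: chlorotrimethylsilane, C[Si](C)(C)Cl
Why: Kinetic γ-deprotonation of the β-silyloxy enoate at the methoxy-bearing CH2 group gives an extended ester dienolate that is trapped on the ester oxygen (vinylogous enolate O-silylation), and the new enol ether bond should form with the methoxy group away from the alkyl-bearing carbon, that is 3Z, which places hydrogen and not methoxy on the inside of the s-cis diene.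

Step 5
Reactants: 6 (3Z)-2-henicosyl-1,4-dimethoxy-1,3-bis(trimethylsilyloxy)buta-1,3-diene; 7 but-3-yn-2-one
Product: 9 1-(3-henicosyl-2,4-dihydroxy-5-methoxyphenyl)ethan-1-one, via cyclohexa-1,4-diene cycloadduct 8 (not isolated)
Conditions: toluene, −78 → 20 °C; then 1 M HCl, THF, 20 °C
Reagents that add atoms: none
Why: The donor-substituted diene and the acceptor-substituted alkyne should combine in a normal-electron-demand, highly asynchronous Diels–Alder reaction: the C5–C6 bond forms first between the methoxy-bearing diene terminus and the unsubstituted alkyne carbon, the C1–C2 bond follows between the acetyl-bearing alkyne carbon and the ketene acetal carbon, and a fully stepwise Mukaiyama–Michael addition followed by attack of the allenolate carbon on the silylated ester carbon would reach the same cyclohexa-1,4-diene 8. The closest known reaction type is the cycloaddition–aromatisation of 1-alkoxy-1,3-bis(silyloxy)buta-1,3-dienes with acetylenic esters and ketones to give acyl- and alkoxycarbonyl-resorcinols. The single new ring, a six-membered carbocycle, is closed by this intermolecular [4+2] process, suprafacial on both partners (in the stepwise limit by a 6-exo-trig closure onto the ester-derived carbon). On acidic work-up the mixed methyl silyl ketal at C2 collapses with loss of methanol and trimethylsilanol, the silyl enol ether at C4 is hydrolysed, and the resulting cyclohexenedione tautomerises to the arene; the two sp3 centres of 8 (C2 and C5) vanish in this process, so no stereocentre has to be controlled. The step needs regioselectivity, which the matched polarisation secures, because the three donor oxygens on C2 and C4 make C5 the most nucleophilic carbon, the alkyl-bearing C3 is blocked and the ynone is electrophilic only at its terminal carbon; it also needs discrimination between the two methoxy groups, which is built in, since only the C2 methoxy sits on a ketal carbon and can leave, whereas the C5 methoxy is an ordinary ether whose carbon keeps its hydrogen until tautomerisation.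

Step 6
Reactants: 9 1-(3-henicosyl-2,4-dihydroxy-5-methoxyphenyl)ethan-1-one
Product: 11 3-henicosyl-5-methoxybenzene-1,2,4-triol, via aryl acetate 10 (not isolated)
Conditions: 30% H2O2 (1.1 equiv), NaOH, THF/H2O, 0 → 20 °C, argon; then Na2SO3, 1 M HCl; crude used at once
Reagents that add atoms: hydrogen peroxide, OO
Why: Dakin oxidation, in which hydroperoxide anion adds to the acetyl carbonyl, the aryl group made electron-rich by its ortho and para oxygens migrates to oxygen to give aryl acetate 10, and hydroxide cleaves that ester; the inert atmosphere, the near-stoichiometric peroxide and the sulfite quench should protect the oxidation-prone triol.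

Step 7
Reactants: 11 3-henicosyl-5-methoxybenzene-1,2,4-triol
Product: 12 3-henicosyl-2-hydroxy-5-methoxycyclohexa-2,5-diene-1,4-dione
Conditions: FeCl3, THF/H2O, 0 → 20 °C
Reagents that add atoms: none
Why: Oxidation of a hydroxyhydroquinone to a 2-hydroxy-1,4-benzoquinone by a mild one-electron oxidant in acidic medium removes two hydrogens from the para-related hydroxyl pair on C1 and C4, and the alternative ortho-quinone is only a tautomer of the same vinylogous acid, so no regiochemical issue arises.

Compound list
1 | henicosan-1-ol | CCCCCCCCCCCCCCCCCCCCCO | starting material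
2 | 1-iodohenicosane | CCCCCCCCCCCCCCCCCCCCCI | intermediate
3 | methyl 4-methoxy-3-oxobutanoate | COCC(=O)CC(=O)OC | starting material
4 | methyl 2-henicosyl-4-methoxy-3-oxobutanoate (racemic at C2) | CCCCCCCCCCCCCCCCCCCCCC(C(=O)COC)C(=O)OC | intermediate
5 | methyl 2-henicosyl-4-methoxy-3-(trimethylsilyloxy)but-2-enoate (E/Z mixture) | CCCCCCCCCCCCCCCCCCCCCC(C(=O)OC)=C(COC)O[Si](C)(C)C | intermediate
6 | (3Z)-2-henicosyl-1,4-dimethoxy-1,3-bis(trimethylsilyloxy)buta-1,3-diene (ketene acetal geometry not defined) | CO/C=C(O[Si](C)(C)C)/C(CCCCCCCCCCCCCCCCCCCCC)=C(OC)O[Si](C)(C)C | intermediate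
7 | but-3-yn-2-one | CC(=O)C#C | starting material
8 | 1-[5-henicosyl-3,6-dimethoxy-4,6-bis(trimethylsilyloxy)cyclohexa-1,4-dien-1-yl]ethan-1-one (mixture of racemic diastereomers, not isolated) | CC(=O)C1=CC(OC)C(O[Si](C)(C)C)=C(CCCCCCCCCCCCCCCCCCCCC)C1(OC)O[Si](C)(C)C | intermediate
9 | 1-(3-henicosyl-2,4-dihydroxy-5-methoxyphenyl)ethan-1-one | CCCCCCCCCCCCCCCCCCCCCc1c(O)c(C(C)=O)cc(OC)c1O | intermediate
10 | 3-henicosyl-2,4-dihydroxy-5-methoxyphenyl acetate (not isolated) | CCCCCCCCCCCCCCCCCCCCCc1c(O)c(OC(C)=O)cc(OC)c1O | intermediate
11 | 3-henicosyl-5-methoxybenzene-1,2,4-triol | CCCCCCCCCCCCCCCCCCCCCc1c(O)c(O)cc(OC)c1O | intermediate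
12 | 3-henicosyl-2-hydroxy-5-methoxycyclohexa-2,5-diene-1,4-dione | CCCCCCCCCCCCCCCCCCCCCC1=C(O)C(=O)C=C(OC)C1=O | target

Total step count: 7.
Longest linear sequence: 7 steps (1 → 2 → 4 → 5 → 6 → 9 → 11 → 12); compounds 3 and 7 enter as bought.

Steps most likely to fail

Step 5. The addition may stop after the first carbon–carbon bond without ring closure, the crude diene may lose its silyl groups to adventitious acid or moisture before it reacts, or the ynone may polymerise. The fallback gives up ring construction and functionalises a preformed arene. It sets out from compound 2 and comes back at compound 12. Commercial 4-methoxybenzene-1,3-diol would be protected with MOMCl and iPr2NEt in CH2Cl2 to 1-methoxy-2,4-bis(methoxymethoxy)benzene F1. Lithiation with nBuLi in THF at 0 °C at the carbon between the two acetal oxygens and alkylation with 2 should give 2-henicosyl-4-methoxy-1,3-bis(methoxymethoxy)benzene F2. HCl in MeOH/THF would remove both acetals to give 2-henicosyl-4-methoxybenzene-1,3-diol F3. Teuber oxidation with (KSO3)2NO (KH2PO4 buffer, THF/H2O, catalytic nBu4NHSO4) at the only free ring position, para to one hydroxyl and ortho to the other, should lead directly to 12.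

Step 4. Deprotonation at the methoxy-bearing carbon may be incomplete, the amide may attack silicon and return the enolate, C-silylation may compete, and the diene, which cannot be purified, may hydrolyse during the solvent change. The fallback abandons the lithium dienolate for electrophile-driven soft enolisation. It sets out from compound 4 and comes back at compound 6. Treatment of 4 with Me3SiOTf (2.3 equiv) and Et3N in Et2O at 0 → 20 °C silylates each carbonyl oxygen first and lets the amine remove the adjacent proton afterwards, so both silyl groups are installed in one flask without passing through isolated 5. No new compound is made (entry F0).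

Step 6. The electron-rich triol, or quinone formed from it by traces of oxidant, may be degraded by alkaline peroxide, and aryl migration may be slow because the chelated, doubly deprotonated ketone is a poor electrophile. The fallback replaces the alkaline peroxide reaction by a peracid rearrangement on a protected substrate. It sets out from compound 9 and comes back at compound 11. Benzylation (BnBr, K2CO3, DMF, 60 °C) should give 1-[2,4-bis(benzyloxy)-3-henicosyl-5-methoxyphenyl]ethan-1-one F4. Baeyer–Villiger oxidation (mCPBA, NaHCO3, CH2Cl2), with migration of the electron-rich aryl group, should give 2,4-bis(benzyloxy)-3-henicosyl-5-methoxyphenyl acetate F5. Methanolysis (K2CO3, MeOH/THF) should give 2,4-bis(benzyloxy)-3-henicosyl-5-methoxyphenol F6. Hydrogenolysis (H2, Pd/C, EtOAc) would then release 11 under neutral, oxygen-free conditions.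

Further compounds
F1 | step 5 | 1-methoxy-2,4-bis(methoxymethoxy)benzene | COCOc1ccc(OC)c(OCOC)c1
F2 | step 5 | 2-henicosyl-4-methoxy-1,3-bis(methoxymethoxy)benzene | COCOc1ccc(OC)c(OCOC)c1CCCCCCCCCCCCCCCCCCCCC
F3 | step 5 | 2-henicosyl-4-methoxybenzene-1,3-diol | Oc1ccc(OC)c(O)c1CCCCCCCCCCCCCCCCCCCCC
F0 | step 4 | none | none
F4 | step 6 | 1-[2,4-bis(benzyloxy)-3-henicosyl-5-methoxyphenyl]ethan-1-one | CCCCCCCCCCCCCCCCCCCCCc1c(OCc2ccccc2)c(C(C)=O)cc(OC)c1OCc1ccccc1
F5 | step 6 | 2,4-bis(benzyloxy)-3-henicosyl-5-methoxyphenyl acetate | CCCCCCCCCCCCCCCCCCCCCc1c(OCc2ccccc2)c(OC(C)=O)cc(OC)c1OCc1ccccc1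
F6 | step 6 | 2,4-bis(benzyloxy)-3-henicosyl-5-methoxyphenol | CCCCCCCCCCCCCCCCCCCCCc1c(OCc2ccccc2)c(O)cc(OC)c1OCc1ccccc1
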